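(The numbers in the tables come from a simulation with constants of no real substance; noise was put on by code.)

Two questions stand for this flask: when, within the time allowed, it holds most target, and how much.

| setting | dawn | winter | spring | flask |
|---|---|---|---|---|
| starting material | 0.020 M | 0.020 M | 0.010 M | 0.020 M |
| reagent | 0.010 M (fed, over 40 s) | 0.040 M (fed, over 40 s) | 0.020 M (fed, over 40 s) | 0.0200 M (fed, over 40 s) |
| remark | run made earlier; the fed solution adds 0.25 times the starting volume | run made earlier; the fed solution adds 0.25 times the starting volume | run made earlier; the fed solution adds 0.25 times the starting volume | the fed solution adds 0.25 times the starting volume |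
| time |  |  |  | 3.0 h |

| run | time / min | target / % | starting material / % |
|---|---|---|---|
| dawn | 12.0 | 2 | 100 |
| dawn | 20.0 | 0 | 101 |
| dawn | 30.0 | 7 | 98 |
| dawn | 40.0 | 12 | 82 |
| dawn | 60.0 | 26 | 61 |
| dawn | 120 | 22 | 54 |
| winter | 12.0 | 34 | 64 |
| winter | 20.0 | 77 | 8 |
| winter | 30.0 | 71 | 1 |
| winter | 40.0 | 59 | 2 |
| winter | 60.0 | 52 | 0 |
| winter | 120 | 42 | 1 |
| spring | 12.0 | 0 | 102 |
| spring | 20.0 | 5 | 95 |
| spring | 40.0 | 25 | 70 |
| spring | 60.0 | 54 | 24 |
| spring | 120 | 46 | 0 |

(scatter of a reading: 2 percentage points)

- charges are per starting volume, the dose included; the dosed solution carries all of it

- when, up to 3.0 h, the flask holds most target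
- the amount of target, in percent of the starting material charged, at that time

Turn the question round. For the most target to stand at the very end, target has to be still rising there: either what has formed stays, and the runs show it as the whole of what has reacted, or starting material is still being used up at the end. In winter the last reading gives 42.4%: that is the settled share, target at the last reading over the starting material gone by then. Take winter because it peaked earliest; spring, later to peak, reads 46.0%. If you use an even split of the reacted material as the zero of the scale, winter stands 7.6 percentage points below zero, so what has formed does not stay. Indeed winter's target reads 77% at 20.0 min, and at the end it reads lower. The other way needs starting material still going at the end, and winter's reads 1% already at 30.0 min.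

So I expect an early peak in this flask. Its reagent charge lies between dawn's and winter's, with the same starting material, so I place the peak between 20.0 min and 60.0 min, and its height between 42.4% and 77%.

The forecast, “Balancing formation against loss”, says 0.75 h and 58%. The flask gives 56.6% at 0.742 h.

    starting material + reagent + by-product → target + 2 by-product (k = 1000 M⁻² min⁻¹)
    reagent → decomposition product (k = 2.10 × 10⁻⁴ min⁻¹)
    target ⇌ isomer of the product (K = 1.50, k = 0.0220 min⁻¹)
    starting material + reagent → target + by-product (k = 0.0270 M⁻¹ min⁻¹)

The rest of what reacted is isomer of the product: taking away the passing of target into it, both ways, lifts the highest target from 56.6% to 96.9%, the largest single effect. At 3.00 h this flask's target over what has reacted is 40.8%, against the share of 42.4%. Now take a neighbour with 0.080 M of starting material, where reagent is the limiting reagent: its charge covers 25.0% of the starting material, so the share gives 10.6%. The computed end target is 10.0%, with reagent at 0%.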